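**Assumption:** the target (C29H24O6) has no stereocentre, and its 18-membered ring is taken to be conformationally mobile. No enantiomer therefore needs to be set, and the E-alkenes made on the way are removed by hydrogenation.

## Retrosynthetic overview
1. The last and only ring formation closes the 18-membered macrocycle at the quinone C5–O(aryl) bond. An open-chain hydroquinone-diphenol undergoes dehydrogenative oxa-Michael cyclisation.
2. The hydroquinone level of the quinone ring comes from a 5-substituted vanillin, whose CHO is converted to OH by Dakin oxidation. One hydrogenation saturates both bridges and removes both benzyl groups.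
3. The bridge next to the quinone ring comes from a Heck reaction of 5-iodovanillin with a styrene. The other bridge comes from a Horner–Wadsworth–Emmons (HWE) olefination of an aldehyde.
4. The other diaryl ether is made first by Chan–Lam C–O coupling of 4-benzyloxy-3-hydroxybenzaldehyde with 4-vinylphenylboronic acid.

## Route

**Step 1**
Reactants: 1 4-(benzyloxy)-3-hydroxybenzaldehyde; 2 4-vinylphenylboronic acid
Product: 3 4-(benzyloxy)-3-(4-ethenylphenoxy)benzaldehyde
Conditions: Cu(OAc)2 (1.0 equiv), pyridine (5 equiv), 4 Å MS, CH2Cl2, dry air, rt, 24 h (2: 1.5 equiv)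
Reagents that add atoms: none
Why: Chan–Lam–Evans O-arylation works at room temperature on ortho-alkoxyphenols and leaves the aldehyde, benzyl ether and vinyl group untouched, so the two arms carry different handles (CHO and vinyl) from the start.

**Step 2**
Reactants: 4 3-(benzyloxy)benzyl bromide
Product: 5 diethyl [3-(benzyloxy)benzyl]phosphonate
Conditions: P(OEt)3 (neat, 1.5 equiv), 130 °C, 4 h, then distil off the excess
Reagents that add atoms: triethyl phosphite, CCOP(OCC)OCC
Why: Michaelis–Arbuzov reaction of a reactive benzylic bromide, driven by loss of volatile ethyl bromide.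

**Step 3**
Reactants: 3 4-(benzyloxy)-3-(4-ethenylphenoxy)benzaldehyde; 5 diethyl [3-(benzyloxy)benzyl]phosphonate
Product: 6 1-(benzyloxy)-4-{(E)-2-[3-(benzyloxy)phenyl]ethenyl}-2-(4-ethenylphenoxy)benzene
Conditions: KOtBu (1.2 equiv), THF, 0 °C to rt
Reagents that add atoms: none
Why: HWE olefination of an aromatic aldehyde with a benzyl phosphonate gives the E-stilbene cleanly, and the styrene is inert to the base.

**Step 4**
Reactants: 6 the stilbene-styrene from step 3; 7 5-iodovanillin (4-hydroxy-3-iodo-5-methoxybenzaldehyde)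
Product: 8 4-hydroxy-3-methoxy-5-[(E)-2-(4-{2-(benzyloxy)-5-[(E)-2-(3-benzyloxyphenyl)ethenyl]phenoxy}phenyl)ethenyl]benzaldehyde
Conditions: Pd(OAc)2 (5 mol %), P(o-tol)3 (10 mol %), Et3N (3 equiv), DMF, 90 °C
Reagents that add atoms: none
Why: Mizoroki–Heck arylation occurs at the terminal carbon of the monosubstituted styrene, while the 1,2-disubstituted stilbene reacts far more slowly and the aryl iodide couples with its phenol free.

**Step 5**
Reactants: 8 the bis-stilbene aldehyde from step 4
Product: 10 2-methoxy-6-[(E)-2-(4-{2-(benzyloxy)-5-[(E)-2-(3-benzyloxyphenyl)ethenyl]phenoxy}phenyl)ethenyl]benzene-1,4-diol, via aryl formate 9 (not isolated)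
Conditions: 30 % H2O2 (1.1 equiv), NaOH (2 equiv), degassed THF/H2O, 0 °C, Ar; then Na2S2O4 wash, HCl to pH 3
Reagents that add atoms: hydrogen peroxide, OO
Why: Dakin oxidation of a p-hydroxybenzaldehyde proceeds by hydroperoxide addition, aryl migration and formate hydrolysis, the unactivated stilbenes do not react with alkaline H2O2, and any adventitious quinone is reduced back in step 6.

**Step 6**
Reactants: 10 the bis-stilbene hydroquinone from step 5
Product: 11 2-[2-(4-{2-hydroxy-5-[2-(3-hydroxyphenyl)ethyl]phenoxy}phenyl)ethyl]-6-methoxybenzene-1,4-diol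
Conditions: H2 (1 atm), 10 % Pd/C, EtOAc/MeOH, rt; filter under Ar and use directly
Reagents that add atoms: none
Why: One catalytic hydrogenation/hydrogenolysis saturates both stilbenes and cleaves both benzyl ethers, while the diaryl ether and methyl ether are stable.

**Step 7 (key step)**
Reactants: 11 the open-chain hydroquinone-diphenol from step 6
Product: 14 target, via seco-quinone 12 (not isolated), via macrocyclic hydroquinone 13 (not isolated)
Conditions: 3,3',5,5'-tetra-tert-butyl-4,4'-diphenoquinone (DPQ, 2.2 equiv), Cs2CO3 (50 mol %), degassed THF/DMF 4:1, 35 °C, Ar; 11 added by syringe pump over 12 h (final 1 mM); AcOH quench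
Reagents that add atoms: none
Why: Proposed new method: a dehydrogenative oxa-Michael macrocyclisation in which the hindered, nucleophile-inert DPQ first oxidises only the hydroquinone (simple phenoxides lie far above its potential) to 2-methoxy-6-alkylquinone 12, the caesium 3-alkylphenoxide then adds through oxygen at C5, which is the only electrophilic CH because the OMe deactivates C4=O as a vinylogous ester and makes C3 electron-rich, aromatising tautomerisation makes the addition irreversible to give 13, and a second equivalent of DPQ gives 14; the other free phenol cannot compete within the molecule because it would close a strained 12-membered [8]paracyclophane-type ring, and the closest known reaction types are oxidative amine/thiol addition to quinones and phenoxide addition–elimination on haloquinones.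

## Compound list
1 | 4-(benzyloxy)-3-hydroxybenzaldehyde | O=Cc1ccc(OCc2ccccc2)c(O)c1 | starting material
2 | 4-vinylphenylboronic acid | C=Cc1ccc(cc1)B(O)O | starting material
3 | 4-(benzyloxy)-3-(4-ethenylphenoxy)benzaldehyde | O=Cc1ccc(OCc2ccccc2)c(Oc2ccc(C=C)cc2)c1 | intermediate
4 | 3-(benzyloxy)benzyl bromide | BrCc1cccc(OCc2ccccc2)c1 | starting material
5 | diethyl [3-(benzyloxy)benzyl]phosphonate | CCOP(=O)(OCC)Cc1cccc(OCc2ccccc2)c1 | intermediate
6 | 1-(benzyloxy)-4-{(E)-2-[3-(benzyloxy)phenyl]ethenyl}-2-(4-ethenylphenoxy)benzene | C=Cc1ccc(cc1)Oc1cc(/C=C/c2cccc(OCc3ccccc3)c2)ccc1OCc1ccccc1 | intermediate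
7 | 5-iodovanillin | COc1cc(C=O)cc(I)c1O | starting material
8 | bis-(E)-stilbene vanillin-type aldehyde | COc1cc(C=O)cc(/C=C/c2ccc(cc2)Oc2cc(/C=C/c3cccc(OCc4ccccc4)c3)ccc2OCc2ccccc2)c1O | intermediate
9 | aryl formate from the Dakin migration | COc1cc(OC=O)cc(/C=C/c2ccc(cc2)Oc2cc(/C=C/c3cccc(OCc4ccccc4)c3)ccc2OCc2ccccc2)c1O | intermediate (not isolated)
10 | bis-(E)-stilbene methoxyhydroquinone | COc1cc(O)cc(/C=C/c2ccc(cc2)Oc2cc(/C=C/c3cccc(OCc4ccccc4)c3)ccc2OCc2ccccc2)c1O | intermediate
11 | open-chain hydroquinone-diphenol | COc1cc(O)cc(CCc2ccc(cc2)Oc2cc(CCc3cccc(O)c3)ccc2O)c1O | intermediate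
12 | seco-quinone (2-methoxy-6-alkyl-1,4-benzoquinone) | COC1=CC(=O)C=C(CCc2ccc(cc2)Oc2cc(CCc3cccc(O)c3)ccc2O)C1=O | intermediate (not isolated)
13 | macrocyclic hydroquinone | COc1cc(O)c2c(CCc3ccc(cc3)Oc3cc(ccc3O)CCc3cccc(c3)O2)c1O | intermediate (not isolated)
14 | target | COC1=CC(=O)C2=C(CCc3ccc(cc3)Oc3cc(ccc3O)CCc3cccc(c3)O2)C1=O | target

## Summary
Total steps: 7. Longest linear sequence: 6 (steps 1, 3, 4, 5, 6, 7).

## Steps most likely to fail

**Step 7 (new macrocyclisation).** The risks are C-attack instead of O-attack, oligomerisation, and base-induced quinone-methide tautomerisation of the alkylquinone. The fallback sets out from 11 and returns at 14, and it replaces C–H functionalisation by known halide displacement.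
- Oxidise 11 with aqueous FeCl3 in MeCN and isolate seco-quinone 12.
- Add dry HCl in CHCl3/Et2O. This classical 1,4-hydrohalogenation of a quinone follows the same C5 regiochemistry and gives the 5-chlorohydroquinone F1.
- Reoxidise with FeCl3 to the 5-chloro-2-methoxy-6-alkylquinone F2.
- Cyclise by phenoxide addition–elimination (Cs2CO3, DMF, 1 mM, rt) to 14.

**Step 5 (Dakin oxidation).** The electron-rich styrylhydroquinone may over-oxidise in alkaline peroxide. The fallback sets out from 6 and returns at 12, and it avoids the aldehyde-to-phenol conversion altogether.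
- Heck-couple 6 with purchased 2-iodo-6-methoxyphenol to give the bis-stilbene guaiacol F3.
- Hydrogenate (H2, Pd/C) to the triphenol F4.
- Oxidise the 2-methoxy-6-alkylphenol ring at its free para position with Co(salen)/O2 in DMF to isolated 12. This ring is the most electron-rich phenol and the only 2,6-disubstituted one.
- Run step 7 on 12 with only 1.1 equiv DPQ.

**Step 4 (Heck reaction).** The free o-iodophenoxide may be sluggish and the styrene may polymerise. The fallback sets out from 6 and returns at 11, and it forms an sp3–sp2 bond instead.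
- Hydroborate the terminal vinyl group selectively with 9-BBN in THF to the B-alkyl borane F5.
- Couple F5 with 7 by B-alkyl Suzuki–Miyaura reaction (PdCl2(dppf), K3PO4, DMF/H2O, 60 °C) to the aldehyde F6, whose bridge is already saturated.
- Carry out the Dakin oxidation as in step 5 to give hydroquinone F7.
- Treat with H2 and Pd/C to give 11.

## Further compounds
F1 | step 7 | 5-chlorohydroquinone of the open-chain compound | COc1cc(O)c(Cl)c(CCc2ccc(cc2)Oc2cc(CCc3cccc(O)c3)ccc2O)c1O
F2 | step 7 | 5-chloro-2-methoxy-6-alkyl-1,4-benzoquinone (open chain) | COC1=CC(=O)C(Cl)=C(CCc2ccc(cc2)Oc2cc(CCc3cccc(O)c3)ccc2O)C1=O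
F3 | step 5 | bis-(E)-stilbene 2-methoxyphenol | COc1cccc(/C=C/c2ccc(cc2)Oc2cc(/C=C/c3cccc(OCc4ccccc4)c3)ccc2OCc2ccccc2)c1O
F4 | step 5 | open-chain triphenol | COc1cccc(CCc2ccc(cc2)Oc2cc(CCc3cccc(O)c3)ccc2O)c1O
F5 | step 4 | B-alkyl-9-BBN adduct of 6 | B1(CCc2ccc(cc2)Oc2cc(/C=C/c3cccc(OCc4ccccc4)c3)ccc2OCc2ccccc2)C2CCCC1CCC2
F6 | step 4 | aldehyde with saturated bridge to the vanillin ring | COc1cc(C=O)cc(CCc2ccc(cc2)Oc2cc(/C=C/c3cccc(OCc4ccccc4)c3)ccc2OCc2ccccc2)c1O
F7 | step 4 | hydroquinone with saturated bridge, one stilbene left | COc1cc(O)cc(CCc2ccc(cc2)Oc2cc(/C=C/c3cccc(OCc4ccccc4)c3)ccc2OCc2ccccc2)c1O
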